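The C2–C3 bond of the dihydrofuran is the disconnection on which everything rests. C3 is a benzhydryl-type carbon bonded to ring A and to the resorcinol ring, which makes it accessible from a diaryl carbene; C2 is the aryl-substituted carbon on O1, which makes it the CH2 of a benzylic aryl ether. A single dirhodium-catalysed 1,5 C–H insertion therefore forges C2–C3, closes the five-membered ring and fixes C3 in the S configuration. Its precursor is a benzophenone hydrazone in which ring A holds the hydrazone carbon between two identical 2,4-dimethoxybenzyloxy groups, so both methylenes lead to one product; C2 is later equilibrated to trans under Lewis acid.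

Key step: step 7

Ring labels and numbering: ring A is the benzo ring of the benzofuran (C3a to C7a, oxygen on C4, phenethyl arm on C6), ring B the aryl group on C2, ring C the aryl group on C3, ring D the phenyl ring of the phenethyl arm.

Assumption: Rh2(S-PTAD)4 is taken to induce the 3S configuration with this substrate; if the sense proves opposite, Rh2(R-PTAD)4 is used and nothing else changes.

Step 1
Reactants: 1 3,5-dihydroxybenzaldehyde
Product: 2 3,5-bis(methoxymethoxy)benzaldehyde
Conditions: MOMCl (3 equiv), i-Pr2NEt (4 equiv), DMF, 0 °C to rt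
Reagents that add atoms: chloromethyl methyl ether, COCCl
Why: O-alkylation of both phenols (MOM acetal protection) with an amine base leaves the aldehyde untouched and installs the two groups that later direct the metalation.

Step 2
Reactants: 2 3,5-bis(methoxymethoxy)benzaldehyde; 3 (4-methoxybenzyl)triphenylphosphonium chloride
Product: 5 1,3-bis(methoxymethoxy)-5-[2-(4-methoxyphenyl)ethenyl]benzene (E/Z mixture), via phosphorus ylide 4 (not isolated)
Conditions: 3 (1.2 equiv), KOt-Bu (1.3 equiv), THF, 0 °C; then 2, 0 °C to rt
Reagents that add atoms: none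
Why: Wittig olefination of an aromatic aldehyde with a semi-stabilised benzylic ylide gives the stilbene, whose E/Z mixture does not matter because the double bond is saturated in the next step.

Step 3
Reactants: 5 1,3-bis(methoxymethoxy)-5-[2-(4-methoxyphenyl)ethenyl]benzene
Product: 6 1,3-bis(methoxymethoxy)-5-[2-(4-methoxyphenyl)ethyl]benzene
Conditions: H2 (1 atm), 10% Pd/C, EtOAc, rt
Reagents that add atoms: none
Why: Heterogeneous catalytic hydrogenation reduces both alkene isomers to the bibenzyl under neutral conditions that leave MOM acetals and aryl methyl ethers intact.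

Step 4
Reactants: 6 1,3-bis(methoxymethoxy)-5-[2-(4-methoxyphenyl)ethyl]benzene; 7 3,5-dimethoxybenzonitrile
Product: 10 [2,6-dihydroxy-4-[2-(4-methoxyphenyl)ethyl]phenyl](3,5-dimethoxyphenyl)methanone, via aryllithium 8 (not isolated), via N-lithio ketimine 9 (not isolated)
Conditions: n-BuLi (1.2 equiv), THF, 0 °C; 7, −78 °C to rt; then 3 M HCl/MeOH, 60 °C
Reagents that add atoms: water, O
Why: Directed ortho-metalation occurs at the ring position flanked by both OMOM groups (doubly chelated, most acidic), the aryllithium adds once to the nitrile because the N-lithio ketimine resists further addition, and hot methanolic HCl then hydrolyses the ketimine to the ketone (the hydrolysis stage of a Hoesch ketone synthesis) while cleaving both MOM acetals, with methanol trapping the formaldehyde unit as dimethoxymethane.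

Step 5
Reactants: 10 [2,6-dihydroxy-4-[2-(4-methoxyphenyl)ethyl]phenyl](3,5-dimethoxyphenyl)methanone; 11 2,4-dimethoxybenzyl alcohol
Product: 12 [2,6-bis(2,4-dimethoxybenzyloxy)-4-[2-(4-methoxyphenyl)ethyl]phenyl](3,5-dimethoxyphenyl)methanone
Conditions: 11 (2.6 equiv), PPh3 (2.6 equiv), DIAD (2.6 equiv), THF, 0 °C to 40 °C
Reagents that add atoms: none
Why: Mitsunobu etherification, in which each phenol (acidified by the ortho acyl group) is deprotonated by the PPh3/DIAD betaine and alkylated at oxygen by the alkoxyphosphonium ion of the primary benzylic alcohol, avoids the unstable 2,4-dimethoxybenzyl halides.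

Step 6
Reactants: 12 [2,6-bis(2,4-dimethoxybenzyloxy)-4-[2-(4-methoxyphenyl)ethyl]phenyl](3,5-dimethoxyphenyl)methanone
Product: 13 [2,6-bis(2,4-dimethoxybenzyloxy)-4-[2-(4-methoxyphenyl)ethyl]phenyl](3,5-dimethoxyphenyl)methanone hydrazone
Conditions: N2H4·H2O (30 equiv), AcOH (cat.), n-BuOH, 120 °C, sealed tube
Reagents that add atoms: hydrazine hydrate, NN.O
Why: Hydrazone formation by condensation needs a large excess of hydrazine, acid catalysis and heat because both faces of the carbonyl are screened by the ortho benzyloxy groups, the excess also suppressing azine formation, and the C=N geometry is immaterial.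

Step 7
Reactants: 13 [2,6-bis(2,4-dimethoxybenzyloxy)-4-[2-(4-methoxyphenyl)ethyl]phenyl](3,5-dimethoxyphenyl)methanone hydrazone
Product: 15 (2R,3S)-4-(2,4-dimethoxybenzyloxy)-2-(2,4-dimethoxyphenyl)-3-(3,5-dimethoxyphenyl)-6-[2-(4-methoxyphenyl)ethyl]-2,3-dihydro-1-benzofuran (cis), via diaryldiazomethane 14 (not isolated)
Conditions: MnO2 (10 equiv), CH2Cl2, 0 °C, filter through Celite; filtrate added over 1 h to Rh2(S-PTAD)4 (1 mol%; tetrakis[(S)-N-phthaloyl-(1-adamantyl)glycinato]dirhodium), CH2Cl2, 0 °C to rt
Reagents that add atoms: none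
Why: MnO2 dehydrogenates the hydrazone to diaryldiazomethane 14, which loses N2 on the dirhodium tetracarboxylate to give an electrophilic donor/donor rhodium carbene; this inserts, through a concerted three-centre transition state with hydride-shift character, into a C–H bond of an ether methylene that lies 1,5 to the carbene carbon and is activated by the ether oxygen and by ring B. The closest known reaction type is the enantioselective intramolecular C–H insertion of diaryl rhodium carbenes into benzylic ether C–H bonds, which delivers cis-2,3-diaryl-2,3-dihydrobenzofurans. The ring O1–C2–C3–C3a–C7a closes as a five-membered ring by 1,5 C–H insertion, C2–C3 being the only new skeletal bond. C3 is set by the chiral carboxylate ligands, which choose the face of the carbene that is attacked (equivalently, which of the two enantiotopic benzyloxy groups of ring A reacts), and C2 is set relative to C3 by the compact transition state that holds the two aryl groups cis, giving 2R,3S. The step needs site selectivity and enantioface selectivity: the substrate secures the first because the two ether methylenes are the only C–H bonds in a 1,5 relationship and are interchangeable by the local symmetry of ring A, the unused ether simply remaining on O4, and the catalyst supplies the second. Slow addition keeps the diazo concentration low against azine formation, and any trans isomer of the same C3 configuration converges later because C2 is equilibrated.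

Step 8
Reactants: 15 (2R,3S)-4-(2,4-dimethoxybenzyloxy)-2-(2,4-dimethoxyphenyl)-3-(3,5-dimethoxyphenyl)-6-[2-(4-methoxyphenyl)ethyl]-2,3-dihydro-1-benzofuran
Product: 16 (2R,3S)-2-(2,4-dimethoxyphenyl)-3-(3,5-dimethoxyphenyl)-6-[2-(4-methoxyphenyl)ethyl]-2,3-dihydro-1-benzofuran-4-ol (cis)
Conditions: H2 (1 atm), 10% Pd/C, EtOAc, rt, stopped at full conversion
Reagents that add atoms: none
Why: Catalytic hydrogenolysis (O-debenzylation) cleaves the unhindered primary benzylic C–O bond of the spare ether and releases inert 2,4-dimethoxytoluene, while the ring C2–O1 bond, secondary and shielded by the two cis aryl groups, should persist as the cyclic benzylic ether of a flavan does under debenzylation, and removing this group now keeps a benzylating agent out of the Lewis acid step.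

Step 9
Reactants: 16 (2R,3S)-2-(2,4-dimethoxyphenyl)-3-(3,5-dimethoxyphenyl)-6-[2-(4-methoxyphenyl)ethyl]-2,3-dihydro-1-benzofuran-4-ol
Product: 18 (2S,3S)-2-(2,4-dihydroxyphenyl)-3-(3,5-dihydroxyphenyl)-6-[2-(4-hydroxyphenyl)ethyl]-2,3-dihydro-1-benzofuran-4-ol (trans; CNP0329616.1), via ring-opened quinone methide 17 (not isolated)
Conditions: BBr3 (15 equiv), CH2Cl2, −78 °C to rt; then H2O, 0 °C
Reagents that add atoms: none
Why: BBr3 dealkylation of aryl methyl ethers (bromide attack on the methyl group of each borane–ether adduct) frees five phenols, and the same Lewis acid reversibly ionises the C2–O1 bond, assisted by the ortho and para oxygens of ring B, to a ring-opened para-quinone methide whose reclosure under thermodynamic control places the two aryl groups trans, turning C2 from R to S while C3, which is not part of the ionising bond, stays S.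

Compound list
1 | 3,5-dihydroxybenzaldehyde | O=Cc1cc(O)cc(O)c1 | starting material
2 | 3,5-bis(methoxymethoxy)benzaldehyde | O=Cc1cc(OCOC)cc(OCOC)c1 | intermediate
3 | (4-methoxybenzyl)triphenylphosphonium chloride | COc1ccc(C[P+](c2ccccc2)(c2ccccc2)c2ccccc2)cc1.[Cl-] | starting material
4 | (4-methoxybenzylidene)triphenylphosphorane | COc1ccc(C=P(c2ccccc2)(c2ccccc2)c2ccccc2)cc1 | intermediate
5 | 1,3-bis(methoxymethoxy)-5-[2-(4-methoxyphenyl)ethenyl]benzene (E/Z mixture, geometry not specified) | COCOc1cc(C=Cc2ccc(OC)cc2)cc(OCOC)c1 | intermediate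
6 | 1,3-bis(methoxymethoxy)-5-[2-(4-methoxyphenyl)ethyl]benzene | COCOc1cc(CCc2ccc(OC)cc2)cc(OCOC)c1 | intermediate
7 | 3,5-dimethoxybenzonitrile | N#Cc1cc(OC)cc(OC)c1 | starting material
8 | 2-lithio-1,3-bis(methoxymethoxy)-5-[2-(4-methoxyphenyl)ethyl]benzene | [Li]c1c(OCOC)cc(CCc2ccc(OC)cc2)cc1OCOC | intermediate
9 | N-lithio [2,6-bis(methoxymethoxy)-4-[2-(4-methoxyphenyl)ethyl]phenyl](3,5-dimethoxyphenyl)methanimine | [Li]N=C(c1cc(OC)cc(OC)c1)c1c(OCOC)cc(CCc2ccc(OC)cc2)cc1OCOC | intermediate
10 | [2,6-dihydroxy-4-[2-(4-methoxyphenyl)ethyl]phenyl](3,5-dimethoxyphenyl)methanone | O=C(c1cc(OC)cc(OC)c1)c1c(O)cc(CCc2ccc(OC)cc2)cc1O | intermediate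
11 | 2,4-dimethoxybenzyl alcohol | COc1ccc(CO)c(OC)c1 | starting material
12 | [2,6-bis(2,4-dimethoxybenzyloxy)-4-[2-(4-methoxyphenyl)ethyl]phenyl](3,5-dimethoxyphenyl)methanone | O=C(c1cc(OC)cc(OC)c1)c1c(OCc2ccc(OC)cc2OC)cc(CCc2ccc(OC)cc2)cc1OCc1ccc(OC)cc1OC | intermediate
13 | hydrazone of 12 (C=N geometry not specified) | NN=C(c1cc(OC)cc(OC)c1)c1c(OCc2ccc(OC)cc2OC)cc(CCc2ccc(OC)cc2)cc1OCc1ccc(OC)cc1OC | intermediate
14 | 2-[diazo(3,5-dimethoxyphenyl)methyl]-1,3-bis(2,4-dimethoxybenzyloxy)-5-[2-(4-methoxyphenyl)ethyl]benzene | [N-]=[N+]=C(c1cc(OC)cc(OC)c1)c1c(OCc2ccc(OC)cc2OC)cc(CCc2ccc(OC)cc2)cc1OCc1ccc(OC)cc1OC | intermediate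
15 | (2R,3S)-4-(2,4-dimethoxybenzyloxy)-2-(2,4-dimethoxyphenyl)-3-(3,5-dimethoxyphenyl)-6-[2-(4-methoxyphenyl)ethyl]-2,3-dihydro-1-benzofuran (cis) | COc1ccc(CCc2cc(OCc4ccc(OC)cc4OC)c3c(c2)O[C@@H](c2ccc(OC)cc2OC)[C@H]3c2cc(OC)cc(OC)c2)cc1 | intermediate
16 | (2R,3S)-2-(2,4-dimethoxyphenyl)-3-(3,5-dimethoxyphenyl)-6-[2-(4-methoxyphenyl)ethyl]-2,3-dihydro-1-benzofuran-4-ol (cis) | COc1ccc(CCc2cc(O)c3c(c2)O[C@@H](c2ccc(OC)cc2OC)[C@H]3c2cc(OC)cc(OC)c2)cc1 | intermediate
17 | (S)-configured ring-opened para-quinone methide: 4-[2-[2,6-dihydroxy-4-[2-(4-hydroxyphenyl)ethyl]phenyl]-2-(3,5-dihydroxyphenyl)ethylidene]-3-hydroxycyclohexa-2,5-dien-1-one | O=C1C=CC(=C[C@H](c2c(O)cc(CCc3ccc(O)cc3)cc2O)c2cc(O)cc(O)c2)C(O)=C1 | intermediate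
18 | (2S,3S)-2-(2,4-dihydroxyphenyl)-3-(3,5-dihydroxyphenyl)-6-[2-(4-hydroxyphenyl)ethyl]-2,3-dihydro-1-benzofuran-4-ol (trans) | Oc1ccc(CCc2cc(O)c3c(c2)O[C@H](c2ccc(O)cc2O)[C@H]3c2cc(O)cc(O)c2)cc1 | target

Total step count: 9. Longest linear sequence: 9 steps (1 to 18); compounds 3, 7 and 11 are purchased.

Steps most likely to fail

Step 7. The process at risk is consumption of the electron-rich diazo compound by bimolecular paths (azine and tetraarylethene formation) or by nitrogen loss without the catalyst. Material that reacts this way never meets the chiral dirhodium complex, so both throughput and enantiomeric purity at C3 would fall. The fallback sets out from 13 and returns at 15, and it never lets the diazo compound accumulate. Hydrazone 13 is sulfonylated at the terminal nitrogen with 2-(trifluoromethyl)benzenesulfonyl chloride (pyridine, CH2Cl2, 0 °C) to N'-[[2,6-bis(2,4-dimethoxybenzyloxy)-4-[2-(4-methoxyphenyl)ethyl]phenyl](3,5-dimethoxyphenyl)methylidene]-2-(trifluoromethyl)benzenesulfonohydrazide F1. This is deprotonated with NaH in CH2Cl2 at −20 °C in the presence of Rh2(S-PTAD)4. Bamford–Stevens loss of sulfinate releases 14 slowly at low temperature, and the carbene is intercepted by the catalyst as before to give 15.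

Step 6. The process at risk is addition of hydrazine to a carbonyl carbon screened on both faces, which may be too slow, so that forcing conditions start to degrade the benzylic ethers. The fallback sets out from 12 and returns at 13, replacing condensation at C=O by exchange at C=S. Ketone 12 is thionated with Lawesson's reagent (toluene, 100 °C) to [2,6-bis(2,4-dimethoxybenzyloxy)-4-[2-(4-methoxyphenyl)ethyl]phenyl](3,5-dimethoxyphenyl)methanethione F2. Diaryl thioketones exchange sulfur for nitrogen with hydrazine hydrate (EtOH/THF, rt) far more readily than the ketones condense, which should give 13 with loss of hydrogen sulfide.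

Step 9. The process at risk is ether cleavage that stops at partly methylated stages, together with oxidative and adsorptive loss of the hexaphenol during aqueous work-up and chromatography. The fallback sets out from 16 and returns at 18, moving purification to a protected derivative. The crude product of the BBr3 reaction is not isolated but acetylated at once (Ac2O, pyridine, DMAP cat., rt) to 4-[(2S,3S)-4-acetoxy-3-(3,5-diacetoxyphenyl)-6-[2-(4-acetoxyphenyl)ethyl]-2,3-dihydro-1-benzofuran-2-yl]-1,3-phenylene diacetate F3. This hexaacetate should be air-stable and separable on silica from under-cleaved material and from any residual cis isomer. Deacetylation with K2CO3 in degassed MeOH at 0 °C, followed by acidification, then gives 18.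

Further compounds
F1 | step 7 | N'-[[2,6-bis(2,4-dimethoxybenzyloxy)-4-[2-(4-methoxyphenyl)ethyl]phenyl](3,5-dimethoxyphenyl)methylidene]-2-(trifluoromethyl)benzenesulfonohydrazide | FC(F)(F)c1ccccc1S(=O)(=O)NN=C(c1cc(OC)cc(OC)c1)c1c(OCc2ccc(OC)cc2OC)cc(CCc2ccc(OC)cc2)cc1OCc1ccc(OC)cc1OC
F2 | step 6 | [2,6-bis(2,4-dimethoxybenzyloxy)-4-[2-(4-methoxyphenyl)ethyl]phenyl](3,5-dimethoxyphenyl)methanethione | S=C(c1cc(OC)cc(OC)c1)c1c(OCc2ccc(OC)cc2OC)cc(CCc2ccc(OC)cc2)cc1OCc1ccc(OC)cc1OC
F3 | step 9 | 4-[(2S,3S)-4-acetoxy-3-(3,5-diacetoxyphenyl)-6-[2-(4-acetoxyphenyl)ethyl]-2,3-dihydro-1-benzofuran-2-yl]-1,3-phenylene diacetate | CC(=O)Oc1ccc(CCc2cc(OC(C)=O)c3c(c2)O[C@H](c2ccc(OC(C)=O)cc2OC(C)=O)[C@H]3c2cc(OC(C)=O)cc(OC(C)=O)c2)cc1
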